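**Retrosynthetic overview**
- Feature: ring C is a 4-pyranone. Its C4 and O1 both sit on ring A, which is therefore a hidden salicylaldehyde (C4 = formyl carbon, O1 = ortho phenol oxygen). Its C2=C3 unit carries ring B on C2 and the prenyl chain on C3, so it is a hidden unsymmetrical aryl/alkyl alkyne.
- Late disconnections: the 5-O, 2'-O and 4'-O MOM ethers are removed first. The C8 1,1-dimethylallyl group then goes back to a 7-O-prenyl ether (retro aromatic Claisen).
- Key disconnection: C3–C4 and O1–C2 are cut together (rhodium formyl C–H activation and alkyne annulation). This gives a mono-MOM 4-O-prenyl phloroglucinaldehyde and an aryl prenyl alkyne.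
- Halves: 2,4,6-trihydroxybenzaldehyde is 4-O-prenylated and then mono-MOM protected. 2,4-Dihydroxybenzaldehyde is bis-MOM protected, homologated (Ohira–Bestmann) and C-prenylated under copper catalysis.
- Ring order: rings A and B are purchased; ring C is the only ring formed (step 6).

Key step: step 6

Remark on the chemistry: the target has no stereocentre and no configurable double bond, so no stereocontrol is needed. Flavone numbering (O1, C2 to C8a, ring B primed) is used throughout.

**Step 1**
Reactants: 1 2,4,6-trihydroxybenzaldehyde; 2 3-methylbut-2-en-1-ol (prenol)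
Product: 3 2,6-dihydroxy-4-(3-methylbut-2-enyloxy)benzaldehyde
Conditions: 2 (1.0 equiv), PPh3, DIAD, THF, 0 °C to rt
Reagents that add atoms: 3-methylbut-2-en-1-ol (2), CC(C)=CCO
Why: In this Mitsunobu etherification the 4-OH is the most acidic phenol and the only one not hydrogen-bonded to the formyl oxygen, so one equivalent of 2 should O-alkylate it alone, and the neutral SN2 conditions avoid the C-prenylation that phloroglucinol phenoxides undergo with prenyl halides and base.

**Step 2**
Reactants: 3 2,6-dihydroxy-4-(3-methylbut-2-enyloxy)benzaldehyde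
Product: 4 2-hydroxy-6-(methoxymethoxy)-4-(3-methylbut-2-enyloxy)benzaldehyde
Conditions: MOMCl (1.05 equiv), i-Pr2NEt (1.3 equiv), CH2Cl2, 0 °C
Reagents that add atoms: chloromethyl methyl ether (MOMCl), COCCl
Why: In this MOM protection (Williamson-type O-alkylation) the two phenols of 3 are equivalent, and once one is capped the other is held in a strong hydrogen bond to the aldehyde and should be too poor a nucleophile under amine-base conditions to take a second MOM group.

**Step 3**
Reactants: 5 2,4-dihydroxybenzaldehyde
Product: 6 2,4-bis(methoxymethoxy)benzaldehyde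
Conditions: NaH (2.5 equiv), MOMCl (2.5 equiv), DMF, 0 °C to rt
Reagents that add atoms: chloromethyl methyl ether (MOMCl), COCCl
Why: This is an exhaustive MOM protection through the bis-phenoxide, in which full deprotonation by NaH breaks the chelate of the 2-OH so that both oxygens are alkylated.

**Step 4**
Reactants: 6 2,4-bis(methoxymethoxy)benzaldehyde; 7 dimethyl (1-diazo-2-oxopropyl)phosphonate
Product: 8 1-ethynyl-2,4-bis(methoxymethoxy)benzene
Conditions: 7 (1.3 equiv), K2CO3 (2 equiv), MeOH, rt
Reagents that add atoms: dimethyl (1-diazo-2-oxopropyl)phosphonate (7), COP(=O)(OC)C(=[N+]=[N-])C(C)=O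
Why: In this Ohira–Bestmann homologation methoxide deacylates 7, the diazophosphonate anion olefinates the aldehyde, and loss of N2 with a 1,2-hydrogen shift gives the terminal alkyne under mildly basic conditions that MOM ethers tolerate.

**Step 5**
Reactants: 8 1-ethynyl-2,4-bis(methoxymethoxy)benzene; 9 prenyl bromide (1-bromo-3-methylbut-2-ene)
Product: 10 2,4-bis(methoxymethoxy)-1-(5-methylhex-4-en-1-ynyl)benzene
Conditions: 9 (1.2 equiv), CuI (10 mol %), n-Bu4NBr (10 mol %), K2CO3 (1.5 equiv), DMF, rt
Reagents that add atoms: prenyl bromide (9), CC(C)=CCBr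
Why: In this copper-catalysed allylic substitution by a terminal alkyne the copper acetylide formed with carbonate should displace bromide at the unhindered primary carbon (SN2 rather than SN2'), and the weak base at room temperature should keep the skipped enyne from moving into conjugation.

**Step 6**
Reactants: 4 2-hydroxy-6-(methoxymethoxy)-4-(3-methylbut-2-enyloxy)benzaldehyde; 10 2,4-bis(methoxymethoxy)-1-(5-methylhex-4-en-1-ynyl)benzene
Product: 11 2-[2,4-bis(methoxymethoxy)phenyl]-5-(methoxymethoxy)-3-(3-methylbut-2-enyl)-7-(3-methylbut-2-enyloxy)chromen-4-one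
Conditions: 10 (1.2 equiv), [Cp*RhCl2]2 (2.5 mol %), AgSbF6 (10 mol %), Cu(OAc)2 (2.2 equiv), ClCH2CH2Cl, 90 °C, N2
Reagents that add atoms: none
Why: Acetate-assisted ligand exchange puts the only free phenoxide of 4 on the cationic Cp*Rh centre (trivalent rhodium, unmasked from [Cp*RhCl2]2 by AgSbF6), concerted metalation–deprotonation of the adjacent formyl C–H gives a five-membered acyl rhodacycle, alkyne 10 inserts into the Rh–acyl bond (C3–C4), and C–O reductive elimination from the resulting seven-membered oxarhodacycle makes O1–C2, after which Cu(OAc)2 takes monovalent rhodium back to the trivalent state. The closest known reaction type is the rhodium-catalysed oxidative annulation of salicylaldehydes with internal aryl alkyl alkynes, which gives 3-alkyl-2-arylchromones. Ring C, the only ring closed, forms as a formal [4+2] annulation (C4, C4a, C8a and O1 from 4; C3 and C2 from 10) whose ring-closing event is the O1–C2 reductive elimination at the metal. No stereocentre is created. The selectivity needed is the sense of insertion: the aryl-bearing alkyne carbon should end up on rhodium because the forming Rh–C bond is stabilised by the electron-rich aryl group and by five-membered chelation from the ortho MOM oxygen, while the smaller CH2 terminus meets the crowded acyl carbon, so ring B lands on C2 and the prenyl chain on C3. Chemoselectivity also rests on the substrate: the 5-O-MOM group blocks the peri position against a second carbonyl-directed C–H annulation, the excess acetate keeps the medium no more acidic than AcOH so that the MOM and prenyl ethers should hold at 90 °C, and the trisubstituted olefins are poor ligands for the hindered Cp*Rh centre.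

**Step 7**
Reactants: 11 2-[2,4-bis(methoxymethoxy)phenyl]-5-(methoxymethoxy)-3-(3-methylbut-2-enyl)-7-(3-methylbut-2-enyloxy)chromen-4-one
Product: 13 2-[2,4-bis(methoxymethoxy)phenyl]-7-hydroxy-5-(methoxymethoxy)-8-(2-methylbut-3-en-2-yl)-3-(3-methylbut-2-enyl)chromen-4-one, via ortho-dienone 12 (not isolated)
Conditions: PhNEt2, 190 °C, sealed tube, Ar, stopped at full conversion
Reagents that add atoms: none
Why: In this aromatic Claisen rearrangement the [3,3] shift turns the O-prenyl group into a C-bound 1,1-dimethylallyl group and should go to C8, because the C7–C8 bond of chromones has the higher double-bond character (7-allyloxy-chromones and -flavones give 8-allyl products) and C6 is squeezed between the 5-O-MOM group and the C7 oxygen; tautomerisation of 12 then restores ring A, and the amine solvent shields the MOM ethers.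

**Step 8**
Reactants: 13 2-[2,4-bis(methoxymethoxy)phenyl]-7-hydroxy-5-(methoxymethoxy)-8-(2-methylbut-3-en-2-yl)-3-(3-methylbut-2-enyl)chromen-4-one
Product: 14 nigrasin I, 2-(2,4-dihydroxyphenyl)-5,7-dihydroxy-8-(2-methylbut-3-en-2-yl)-3-(3-methylbut-2-enyl)chromen-4-one
Conditions: conc. aq HCl (to ca. 0.3 M), MeOH, 45 °C, quenched with NaHCO3 as soon as the last MOM group is gone
Reagents that add atoms: none
Why: This is an acid-catalysed acetal methanolysis (MOM cleavage), in which phenolic MOM ethers ionise through an oxocarbenium ion far more readily than dilute acid protonates the olefins, the C3 prenyl group has no phenol within reach of a five- or six-membered closure, and the C8 vinyl group would have to pass through a secondary cation.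

**Compound list**
1 | 2,4,6-trihydroxybenzaldehyde | O=Cc1c(O)cc(O)cc1O | starting material
2 | 3-methylbut-2-en-1-ol (prenol) | CC(C)=CCO | starting material
3 | 2,6-dihydroxy-4-(3-methylbut-2-enyloxy)benzaldehyde | O=Cc1c(O)cc(OCC=C(C)C)cc1O | intermediate
4 | 2-hydroxy-6-(methoxymethoxy)-4-(3-methylbut-2-enyloxy)benzaldehyde | O=Cc1c(O)cc(OCC=C(C)C)cc1OCOC | intermediate
5 | 2,4-dihydroxybenzaldehyde | O=Cc1ccc(O)cc1O | starting material
6 | 2,4-bis(methoxymethoxy)benzaldehyde | O=Cc1ccc(OCOC)cc1OCOC | intermediate
7 | dimethyl (1-diazo-2-oxopropyl)phosphonate | COP(=O)(OC)C(=[N+]=[N-])C(C)=O | starting material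
8 | 1-ethynyl-2,4-bis(methoxymethoxy)benzene | C#Cc1ccc(OCOC)cc1OCOC | intermediate
9 | prenyl bromide (1-bromo-3-methylbut-2-ene) | CC(C)=CCBr | starting material
10 | 2,4-bis(methoxymethoxy)-1-(5-methylhex-4-en-1-ynyl)benzene | CC(C)=CCC#Cc1ccc(OCOC)cc1OCOC | intermediate
11 | 2-[2,4-bis(methoxymethoxy)phenyl]-5-(methoxymethoxy)-3-(3-methylbut-2-enyl)-7-(3-methylbut-2-enyloxy)chromen-4-one | COCOc1ccc(-c2oc3cc(OCC=C(C)C)cc(OCOC)c3c(=O)c2CC=C(C)C)c(OCOC)c1 | intermediate
12 | 2-[2,4-bis(methoxymethoxy)phenyl]-5-(methoxymethoxy)-8-(2-methylbut-3-en-2-yl)-3-(3-methylbut-2-enyl)-8H-chromene-4,7-dione (ortho-dienone, racemic at C8, transient, not isolated) | C=CC(C)(C)C1C(=O)C=C(OCOC)C2=C1OC(c1ccc(OCOC)cc1OCOC)=C(CC=C(C)C)C2=O | intermediate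
13 | 2-[2,4-bis(methoxymethoxy)phenyl]-7-hydroxy-5-(methoxymethoxy)-8-(2-methylbut-3-en-2-yl)-3-(3-methylbut-2-enyl)chromen-4-one | C=CC(C)(C)c1c(O)cc(OCOC)c2c(=O)c(CC=C(C)C)c(-c3ccc(OCOC)cc3OCOC)oc12 | intermediate
14 | nigrasin I, 2-(2,4-dihydroxyphenyl)-5,7-dihydroxy-8-(2-methylbut-3-en-2-yl)-3-(3-methylbut-2-enyl)chromen-4-one | C=CC(C)(C)c1c(O)cc(O)c2c(=O)c(CC=C(C)C)c(-c3ccc(O)cc3O)oc12 | target

Total step count: 8
Longest linear sequence: 6 steps (5 → 6 → 8 → 10 → 11 → 13 → 14; steps 3, 4, 5, 6, 7, 8)

**Steps most likely to fail**

Step 6 (key annulation). Four processes could interfere: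
- The crowded, electron-rich acyl rhodacycle may extrude CO before the alkyne inserts.
- The twisted ortho-substituted aryl group may weaken the bias of insertion, so that the alkyne enters the other way round.
- The doubly activated CH2 of the skipped enyne may migrate into conjugation under metal and acetate.
- Lewis-acidic metal salts may strip the prenyl ether or the MOM group next to the carbonyl.

The fallback builds ring C by ionic chemistry, sets out from 4, 8 and 9, and returns at 11. Alkyne 8 is deprotonated with n-BuLi (THF, −78 °C) to the lithium acetylide F1. Somewhat more than two equivalents are added to 4, since the first equivalent is spent on the phenol, to give the racemic propargylic alcohol F2. MnO2 in CH2Cl2 oxidises this to the ortho-hydroxyaryl ynone F3. Catalytic DMAP in DMF then closes ring C by a 6-endo oxa-Michael addition to the 3-unsubstituted flavone F4. Lithium diisopropylamide (THF, −78 °C) metalates C3, a known site of flavone lithiation that here lies between the carbonyl and the 2'-O-MOM group. The resulting 3-lithioflavone F5 is alkylated with prenyl bromide 9 to give 11.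

Step 7 (Claisen rearrangement). Three processes could interfere:
- The shift may go in part to C6.
- The freed 7-OH may react further with the neighbouring vinyl group on prolonged heating (abnormal Claisen shift or ring closure to a dihydrofuran).
- The ether may lose its prenyl group thermally as isoprene.

The fallback moves the [3,3] shift to the symmetrical compound 3, where both ortho positions are the same. It sets out from 3 and returns at 14. Heating 3 in PhNEt2 (about 185 °C) passes through the transient dienone F6 to 2,4,6-trihydroxy-3-(2-methylbut-3-en-2-yl)benzaldehyde F7. MOMCl (2.1 equiv) with i-Pr2NEt caps the unchelated 4-OH and the less hindered 6-OH. The 2-OH, wedged between the formyl group and the quaternary carbon, stays free in the salicylaldehyde F8. The annulation conditions of step 6 with alkyne 10 should give the tetra-MOM chromone F9, and the methanolic HCl of step 8 then gives 14.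

Step 8 (global deprotection). Protonation of the C3 prenyl olefin may lead to addition of methanol or water. Acid may also close the 7-OH onto the C8 vinyl group before the slower 2'- and 4'-MOM ethers have gone.

The fallback avoids Brønsted acid by exchanging the acetals for silyl ethers. It sets out from 13 and returns at 14. TMSOTf with excess 2,2'-bipyridyl in MeCN (0 °C to rt) converts the three aryl MOM ethers into aryl silyl ethers and silylates the 7-OH, giving the tetrakis(trimethylsilyl) ether F10. Water in MeOH at neutral pH then cleaves the four Si–O bonds to give 14.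

**Further compounds**
F1 | step 6 | lithium [2,4-bis(methoxymethoxy)phenyl]acetylide | [Li]C#Cc1ccc(OCOC)cc1OCOC
F2 | step 6 | racemic 3-[2,4-bis(methoxymethoxy)phenyl]-1-[2-hydroxy-6-(methoxymethoxy)-4-(3-methylbut-2-enyloxy)phenyl]prop-2-yn-1-ol | OC(C#Cc1ccc(OCOC)cc1OCOC)c1c(O)cc(OCC=C(C)C)cc1OCOC
F3 | step 6 | 3-[2,4-bis(methoxymethoxy)phenyl]-1-[2-hydroxy-6-(methoxymethoxy)-4-(3-methylbut-2-enyloxy)phenyl]prop-2-yn-1-one | O=C(C#Cc1ccc(OCOC)cc1OCOC)c1c(O)cc(OCC=C(C)C)cc1OCOC
F4 | step 6 | 2-[2,4-bis(methoxymethoxy)phenyl]-5-(methoxymethoxy)-7-(3-methylbut-2-enyloxy)chromen-4-one | COCOc1ccc(-c2cc(=O)c3c(OCOC)cc(OCC=C(C)C)cc3o2)c(OCOC)c1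
F5 | step 6 | 3-lithio-2-[2,4-bis(methoxymethoxy)phenyl]-5-(methoxymethoxy)-7-(3-methylbut-2-enyloxy)chromen-4-one | COCOc1ccc(-c2oc3cc(OCC=C(C)C)cc(OCOC)c3c(=O)c2[Li])c(OCOC)c1
F6 | step 7 | 2,6-dihydroxy-3-(2-methylbut-3-en-2-yl)-4-oxocyclohexa-1,5-diene-1-carbaldehyde (racemic, transient dienone) | C=CC(C)(C)C1C(=O)C=C(O)C(C=O)=C1O
F7 | step 7 | 2,4,6-trihydroxy-3-(2-methylbut-3-en-2-yl)benzaldehyde | C=CC(C)(C)c1c(O)cc(O)c(C=O)c1O
F8 | step 7 | 2-hydroxy-4,6-bis(methoxymethoxy)-3-(2-methylbut-3-en-2-yl)benzaldehyde | C=CC(C)(C)c1c(OCOC)cc(OCOC)c(C=O)c1O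
F9 | step 7 | 2-[2,4-bis(methoxymethoxy)phenyl]-5,7-bis(methoxymethoxy)-8-(2-methylbut-3-en-2-yl)-3-(3-methylbut-2-enyl)chromen-4-one | C=CC(C)(C)c1c(OCOC)cc(OCOC)c2c(=O)c(CC=C(C)C)c(-c3ccc(OCOC)cc3OCOC)oc12
F10 | step 8 | 2-[2,4-bis(trimethylsilyloxy)phenyl]-8-(2-methylbut-3-en-2-yl)-3-(3-methylbut-2-enyl)-5,7-bis(trimethylsilyloxy)chromen-4-one | C=CC(C)(C)c1c(O[Si](C)(C)C)cc(O[Si](C)(C)C)c2c(=O)c(CC=C(C)C)c(-c3ccc(O[Si](C)(C)C)cc3O[Si](C)(C)C)oc12
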